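**Retrosynthetic overview**
- The 1,6-diketone side chain is a masked tetrasubstituted cyclohexene, so the target comes from a late ozonolysis of a β-cyclogeranyl-type 1,2-dioxane; dihydro-β-ionone supplies C6–C15.
- The 1,2-dioxane (the only ring made in the route) is closed through the C6–O bond: a catalyst-controlled Markovnikov cyclisation of a C3 secondary hydroperoxide onto a C6 1,1-disubstituted alkene sets C6.
- The C3–OOH group comes from a second C–O bond formation: SN2 perhydrolysis (inversion) of the triflate of a syn-aldol alcohol.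
- The C5–C6 bond comes from a B-alkyl Suzuki coupling of the enol triflate of dihydro-β-ionone with the 9-BBN adduct of methyl (2S,3R)-3-hydroxy-2-methylpent-4-enoate; an Evans syn-aldol with acrolein sets C2 and C3.
- Ring order: the cyclohexene is bought in, the dioxane is formed in step 6, the cyclohexene is opened in step 7.

Assumption: the sense of induction of the chiral acid in step 6 is not known for this substrate class; the catalyst is taken as the enantiomer that gives the 3,6-cis dioxane, to be identified in the first screen.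

**Route**

Step 1
Reactants: 1 dihydro-β-ionone [4-(2,6,6-trimethylcyclohex-1-en-1-yl)butan-2-one]
Product: 3 4-(2,6,6-trimethylcyclohex-1-en-1-yl)but-1-en-2-yl trifluoromethanesulfonate, via lithium enolate 2 (not isolated)
Conditions: LDA (1.05 equiv), THF, −78 °C; PhNTf2, −78 → 0 °C; aq. NH4Cl
Reagents that add atoms: N-phenyl-bis(trifluoromethanesulfonimide) (PhNTf2), O=S(=O)(N(c1ccccc1)S(=O)(=O)C(F)(F)F)C(F)(F)F
Why: LDA deprotonates the methyl ketone kinetically at the CH3 side and the terminal enolate is trapped on oxygen (kinetic enol triflate formation), giving the 1,1-disubstituted vinyl electrophile; no stereocentre is formed.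

Step 2
Reactants: 4 (S)-4-benzyl-3-propanoyl-1,3-oxazolidin-2-one; 5 acrolein
Product: 7 (4S)-4-benzyl-3-[(2S,3R)-3-hydroxy-2-methylpent-4-enoyl]-1,3-oxazolidin-2-one, via Z-boron enolate 6 (not isolated)
Conditions: Bu2BOTf, iPr2NEt, CH2Cl2, −78 → 0 °C; acrolein, −78 → 0 °C; pH 7 buffer, MeOH, 30% H2O2, 0 °C
Reagents that add atoms: none
Why: Evans syn-aldol reaction in which the Z-boron enolate adds to acrolein through a closed Zimmerman–Traxler chair with the benzyl group shielding one face, setting C2 (S) and C3 (R).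

Step 3
Reactants: 7 (4S)-4-benzyl-3-[(2S,3R)-3-hydroxy-2-methylpent-4-enoyl]-1,3-oxazolidin-2-one
Product: 8 methyl (2S,3R)-3-hydroxy-2-methylpent-4-enoate
Conditions: NaOMe (1.1 equiv), MeOH, −15 °C, 15 min; aq. NH4Cl
Reagents that add atoms: sodium methoxide, [Na+].[O-]C; methanol, CO
Why: Methoxide attacks the exocyclic imide carbonyl (auxiliary methanolysis) at low temperature, releasing the oxazolidinone without retro-aldol or epimerisation of C2 or C3.

Step 4
Reactants: 8 methyl (2S,3R)-3-hydroxy-2-methylpent-4-enoate; 3 4-(2,6,6-trimethylcyclohex-1-en-1-yl)but-1-en-2-yl trifluoromethanesulfonate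
Product: 10 methyl (2S,3R)-3-hydroxy-2-methyl-6-methylidene-8-(2,6,6-trimethylcyclohex-1-en-1-yl)octanoate, via bis-boryl adduct 9 (not isolated)
Conditions: 9-BBN (2.3 equiv), THF, 0 °C → rt; then 3, PdCl2(dppf) (5 mol %), AsPh3 (5 mol %), aq. K3PO4, DMF, rt
Reagents that add atoms: none
Why: 9-BBN hydroborates only the monosubstituted alkene at its terminus (the free OH is masked in situ as its borinate) and the primary alkylborane undergoes B-alkyl Suzuki–Miyaura coupling with the enol triflate, forming C5–C6 without touching C2 or C3.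

Step 5
Reactants: 10 methyl (2S,3R)-3-hydroxy-2-methyl-6-methylidene-8-(2,6,6-trimethylcyclohex-1-en-1-yl)octanoate
Product: 12 methyl (2S,3S)-3-hydroperoxy-2-methyl-6-methylidene-8-(2,6,6-trimethylcyclohex-1-en-1-yl)octanoate, via secondary triflate 11 (not isolated)
Conditions: Tf2O (1.05 equiv), 2,6-lutidine, CH2Cl2, −78 °C; then anhydrous H2O2 in Et2O (10 equiv), −78 → −20 °C
Reagents that add atoms: hydrogen peroxide, OO
Why: The triflate formed at −78 °C is displaced by neutral hydrogen peroxide (α-effect nucleophile) in an SN2 perhydrolysis with inversion (3R → 3S), and the non-basic medium disfavours β-elimination to the enoate.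

Step 6
Reactants: 12 methyl (2S,3S)-3-hydroperoxy-2-methyl-6-methylidene-8-(2,6,6-trimethylcyclohex-1-en-1-yl)octanoate
Product: 13 methyl (2S)-2-[(3S,6S)-6-methyl-6-[2-(2,6,6-trimethylcyclohex-1-en-1-yl)ethyl]-1,2-dioxan-3-yl]propanoate
Conditions: IDPi (confined chiral imidodiphosphorimidate Brønsted acid, N-triflyl core, 3,3′-diaryl-BINOL walls; 5 mol %; enantiomer chosen for the 6S configuration of 13), cyclohexane, 25–40 °C
Reagents that add atoms: none
Why: Proposed new method: asymmetric intramolecular Markovnikov hydroperoxylation of an unactivated 1,1-disubstituted alkene, in which the OOH group hydrogen-bonds to the catalyst anion while the acidic proton goes to the terminal =CH2 in a concerted asynchronous step, the incipient tertiary cation at C6 is captured by the distal peroxide oxygen in a 6-exo chair with the C3 side chain equatorial, and the chiral pocket (not the substrate, since CH3 and CH2CH2R are sterically alike) selects the alkene face so that the new methyl is equatorial and the C7 chain axial, forming the C6–O bond and setting C6; the closest known reaction type is the IDPi-catalysed asymmetric intramolecular hydroalkoxylation of unactivated alkenols to 2,2-disubstituted tetrahydrofurans, alongside racemic acid-, Hg(II)- or halonium-mediated cyclisations of unsaturated hydroperoxides to 1,2-dioxanes.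

Step 7
Reactants: 13 methyl (2S)-2-[(3S,6S)-6-methyl-6-[2-(2,6,6-trimethylcyclohex-1-en-1-yl)ethyl]-1,2-dioxan-3-yl]propanoate
Product: 15 diacarperoxide B, methyl (2S)-2-[(3S,6R)-6-(4,4-dimethyl-3,8-dioxononyl)-6-methyl-1,2-dioxan-3-yl]propanoate, via secondary ozonide 14 (not isolated)
Conditions: O3, CH2Cl2, −78 °C (Sudan Red 7B end point); PPh3 (1.1 equiv), −78 → 0 °C
Reagents that add atoms: ozone, [O-][O+]=O
Why: Ozonolysis of the only remaining C=C (the electron-rich tetrasubstituted cyclohexene) with reductive work-up unveils the 1,6-diketone, PPh3 reducing the ozonide but not the dialkyl peroxide at or below 0 °C; no stereocentre is touched (the C6 descriptor changes from S to R only because the CIP priorities change).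

**Compound list**

1 | dihydro-β-ionone, 4-(2,6,6-trimethylcyclohex-1-en-1-yl)butan-2-one | CC(=O)CCC1=C(C)CCCC1(C)C | starting material
2 | lithium 4-(2,6,6-trimethylcyclohex-1-en-1-yl)but-1-en-2-olate (kinetic enolate) | [Li+].[O-]C(=C)CCC1=C(C)CCCC1(C)C | intermediate
3 | 4-(2,6,6-trimethylcyclohex-1-en-1-yl)but-1-en-2-yl trifluoromethanesulfonate | C=C(OS(=O)(=O)C(F)(F)F)CCC1=C(C)CCCC1(C)C | intermediate
4 | (S)-4-benzyl-3-propanoyl-1,3-oxazolidin-2-one | CCC(=O)N1[C@@H](Cc2ccccc2)COC1=O | starting material
5 | acrolein (prop-2-enal) | C=CC=O | starting material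
6 | (4S)-4-benzyl-3-[(1Z)-1-[(dibutylboranyl)oxy]prop-1-en-1-yl]-1,3-oxazolidin-2-one (Z-boron enolate) | C/C=C(\OB(CCCC)CCCC)N1[C@@H](Cc2ccccc2)COC1=O | intermediate
7 | (4S)-4-benzyl-3-[(2S,3R)-3-hydroxy-2-methylpent-4-enoyl]-1,3-oxazolidin-2-one | C=C[C@@H](O)[C@H](C)C(=O)N1[C@@H](Cc2ccccc2)COC1=O | intermediate
8 | methyl (2S,3R)-3-hydroxy-2-methylpent-4-enoate | COC(=O)[C@@H](C)[C@H](O)C=C | intermediate
9 | methyl (2S,3R)-5-(9-borabicyclo[3.3.1]nonan-9-yl)-3-[(9-borabicyclo[3.3.1]nonan-9-yl)oxy]-2-methylpentanoate | COC(=O)[C@@H](C)[C@H](OB1C2CCCC1CCC2)CCB1C2CCCC1CCC2 | intermediate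
10 | methyl (2S,3R)-3-hydroxy-2-methyl-6-methylidene-8-(2,6,6-trimethylcyclohex-1-en-1-yl)octanoate | COC(=O)[C@@H](C)[C@H](O)CCC(=C)CCC1=C(C)CCCC1(C)C | intermediate
11 | methyl (2S,3R)-2-methyl-6-methylidene-3-[(trifluoromethanesulfonyl)oxy]-8-(2,6,6-trimethylcyclohex-1-en-1-yl)octanoate | COC(=O)[C@@H](C)[C@H](OS(=O)(=O)C(F)(F)F)CCC(=C)CCC1=C(C)CCCC1(C)C | intermediate
12 | methyl (2S,3S)-3-hydroperoxy-2-methyl-6-methylidene-8-(2,6,6-trimethylcyclohex-1-en-1-yl)octanoate | COC(=O)[C@@H](C)[C@@H](OO)CCC(=C)CCC1=C(C)CCCC1(C)C | intermediate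
13 | methyl (2S)-2-[(3S,6S)-6-methyl-6-[2-(2,6,6-trimethylcyclohex-1-en-1-yl)ethyl]-1,2-dioxan-3-yl]propanoate (C3 side chain and C6 chain cis) | COC(=O)[C@@H](C)[C@@H]1CC[C@](C)(CCC2=C(C)CCCC2(C)C)OO1 | intermediate
14 | methyl (2S)-2-[(3S,6R)-6-methyl-6-[2-(2,2,5-trimethyl-6,7,8-trioxabicyclo[3.2.1]octan-1-yl)ethyl]-1,2-dioxan-3-yl]propanoate (secondary ozonide, mixture at the ozonide bridgeheads) | COC(=O)[C@@H](C)[C@@H]1CC[C@](C)(CCC23OOC(C)(O2)CCCC3(C)C)OO1 | intermediate
15 | diacarperoxide B, methyl (2S)-2-[(3S,6R)-6-(4,4-dimethyl-3,8-dioxononyl)-6-methyl-1,2-dioxan-3-yl]propanoate | COC(=O)[C@@H](C)[C@@H]1CC[C@](C)(CCC(=O)C(C)(C)CCCC(C)=O)OO1 | target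

**Totals and risks**

Total step count: 7. Longest linear sequence: 6 steps (4 + 5 → 7 → 8 → 10 → 12 → 13 → 15); the triflate 3 is made in one step in parallel.

Step 5 (perhydrolysis of the β-triflyloxy ester) may fail through β-elimination to the 2-methyl-2-enoate or through slow SN2 at the β-branched secondary carbon. The fallback closes the ring through the C3–O bond instead and uses known chemistry only. It sets out from 10: Mukaiyama–Isayama silylperoxidation of the 1,1-disubstituted alkene (Co(thd)2, O2, Et3SiH, ClCH2CH2Cl, rt; the tetrasubstituted ring alkene is inert) gives the tertiary silyl peroxide alcohol F1 as a 1:1 mixture at C6. Mesylation (MsCl, pyridine, 0 °C) gives the silylperoxy mesylate F2. Fluoride (TBAF, THF, 0 °C) frees the peroxide anion, which displaces the mesylate in a 6-exo-tet SN2 with inversion at C3. This gives 13 together with its C6 epimer F3, separated by chromatography, and the route is rejoined at 13.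

Step 6 (the new acid-catalysed hydroperoxylation) may fail through acid-induced Hock-type cleavage of the hydroperoxide, peroxylactone formation with the ester, protonation or migration of the ring alkene, or poor facial control. The fallback uses known cycloperoxymercuration chemistry and sets out from 12: Hg(OAc)2 (cat. HClO4, CH2Cl2, rt) closes the ring to the organomercurial dioxane F4 as both C6 epimers. Reductive demercuration (NaBH4, aq. NaOH, 0 °C) then gives 13 and its C6 epimer F3, which are separated by chromatography, and the route is rejoined at 13.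

Step 7 (ozonolysis of a hindered tetrasubstituted alkene beside a peroxide) may fail through anomalous ozonolysis, over-oxidation or partial reduction of the dioxane O–O bond by the phosphine. The fallback avoids ozone and any reductant and sets out from 13: mCPBA (NaHCO3, CH2Cl2, 0 °C) epoxidises the ring alkene to the epoxide F5. Periodic acid (H5IO6, THF/H2O, rt) then cleaves the epoxide to the diketone, and the route is rejoined at 15.

**Further compounds**

F1 | step 5 | methyl (2S,3R,6RS)-3-hydroxy-2,6-dimethyl-6-[(triethylsilyl)peroxy]-8-(2,6,6-trimethylcyclohex-1-en-1-yl)octanoate | COC(=O)[C@@H](C)[C@H](O)CCC(C)(OO[Si](CC)(CC)CC)CCC1=C(C)CCCC1(C)C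
F2 | step 5 | methyl (2S,3R,6RS)-3-(methanesulfonyloxy)-2,6-dimethyl-6-[(triethylsilyl)peroxy]-8-(2,6,6-trimethylcyclohex-1-en-1-yl)octanoate | COC(=O)[C@@H](C)[C@H](OS(C)(=O)=O)CCC(C)(OO[Si](CC)(CC)CC)CCC1=C(C)CCCC1(C)C
F3 | step 5 | methyl (2S)-2-[(3S,6R)-6-methyl-6-[2-(2,6,6-trimethylcyclohex-1-en-1-yl)ethyl]-1,2-dioxan-3-yl]propanoate (C6 epimer of 13) | COC(=O)[C@@H](C)[C@@H]1CC[C@@](C)(CCC2=C(C)CCCC2(C)C)OO1
F4 | step 6 | methyl (2S)-2-[(3S,6RS)-6-[(acetoxymercurio)methyl]-6-[2-(2,6,6-trimethylcyclohex-1-en-1-yl)ethyl]-1,2-dioxan-3-yl]propanoate | COC(=O)[C@@H](C)[C@@H]1CCC(C[Hg]OC(C)=O)(CCC2=C(C)CCCC2(C)C)OO1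
F5 | step 7 | methyl (2S)-2-[(3S,6R)-6-methyl-6-[2-(2,2,6-trimethyl-7-oxabicyclo[4.1.0]heptan-1-yl)ethyl]-1,2-dioxan-3-yl]propanoate | COC(=O)[C@@H](C)[C@@H]1CC[C@](C)(CCC23OC2(C)CCCC3(C)C)OO1
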